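The readings come from a simulation for an exercise; the scatter is artificial.

In a one-step world each substrate molecule has one road, and the share of single ring does not depend on the charge. These flasks are different.

| flask | substrate | remark | time |
|---|---|---|---|
| dusk | 7 mM | run made earlier |  |
| noon | 12 mM | run made earlier |  |
| dawn | 16 mM | run made earlier |  |
| cedar | 14 mM |  | 12 min |
| oak | 10 mM |  | 20 min |

- dusk (time / min: single ring / %, open dimer / %): 2.50: 68, 1; 5.00: 81, 2; 8.00: 85, 0; 10.0: 79, 0; 12.0: 80, 0
- noon (time / min: single ring / %, open dimer / %): 2.50: 61, 0; 5.00: 72, 0; 8.00: 71, 0; 10.0: 72, 0; 12.0: 74, 0
- dawn (time / min: single ring / %, open dimer / %): 1.00: 39, 2; 3.00: 58, 2; 6.00: 66, 0; 8.00: 68, 2; 12.0: 68, 0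

(standard deviation of a reading: 1.5 percentage points)

- a species is counted by the substrate in it: one open dimer or ring dimer or side product counts as two
- a species is counted by the substrate in it: one open trimer counts as three

1. which one finishes higher in share of single ring in all that became single ring or open dimer or open trimer or ring dimer or side product ("neither" within 2 percentage points) (cedar / oak / neither)
2. share of single ring in all that became single ring or open dimer or open trimer or ring dimer or side product, cedar
3. share of single ring in all that became single ring or open dimer or open trimer or ring dimer or side product, oak

The last three readings of single ring average 81.3% at dusk, 72.3% at noon and 67.3% at dawn. So dawn lacks 32.7% of its charge, yet its open dimer reads 0% at 12.0 min, much less than that gap. The two numbers do not clash. Open dimer is one species among several, the others went unread, and a low stock says little about a flow.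

I follow one molecule. Its chance to close per unit time is independent of concentration, while its chance to meet a partner grows with the partner's concentration. I cannot tell from these readings who the partner is, so I assume that it scales with the charge and take the odds of loss against ring, over the whole run, as proportional to the starting [substrate]. I call the charge at which these odds are even the even-odds charge, a selectivity factor in concentration units; the share is then this charge divided by the sum of itself and the actual charge. The runs give 30.5 mM, 31.4 mM and 33.0 mM, so I carry their mean, 31.6 mM. My reckoning gives cedar 69.3% and oak 76.0%.

The forecast says 69.5% for cedar and 75.5% for oak, with oak higher, reading the runs as “first-order ring closure competing with second-order dimerisation”. Its numbers differ slightly from mine.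

The flask gives 70.2% for cedar and 76.4% for oak, so oak finishes higher.

    substrate ⇌ dormant form (K = 1.10, k = 0.400 s⁻¹)
    substrate + single ring → side product (k = 0.600 M⁻¹ s⁻¹)
    2 substrate → open dimer (k = 0.110 M⁻¹ s⁻¹)
    substrate → single ring (k = 0.0200 s⁻¹)
    open dimer → ring dimer (k = 0.0330 s⁻¹)
    substrate + open dimer → open trimer (k = 6.70 M⁻¹ s⁻¹)

In oak at 1.02 min, single ring is made 8.20 times faster than it is used up, each step taken net. Side product reaches 20.8% of the oak charge at 20.0 min, more than open trimer and ring dimer together. Now take a flask like oak with 2.5 mM of substrate. The even-odds charge gives 92.7%, and the computed share is 92.6%.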